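**Assumption:** the SMILES has no stereocentre and the 21-membered ring is too large for stable planar chirality, so the target is achiral and no stereocontrol is needed.

**Retrosynthetic overview**
1. Target 11 ⇐ macrocycle 9: the hydroquinone ring is a 3-aryloxy-5-alkylphenol hydroxylated para to its OH (oxidation to the quinone, then reduction).
2. 9 ⇐ 8 ⇐ 7: the 21-membered ring is closed by intramolecular C–O coupling of the mono-triflate of a bis-resorcinol whose four OH groups are equivalent.
3. 7 ⇐ 5: both benzene rings are made at once by a twofold pyranone → resorcinol isomerisation of a bis(γ-pyranone), a masked bis-triketide.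
4. 5 ⇐ 2 × 1 + 2: double lateral alkylation; the two pyranone methyl carbons plus C12 give the (CH2)14 tether.
5. Ring order: the two arene rings together (step 2), then the macrocycle (step 4).

**Step 1**
Reactants: 1 2,6-dimethyl-4H-pyran-4-one (2.2 equiv); 2 1,12-dibromododecane (1.0 equiv)
Product: 5 2,2'-(tetradecane-1,14-diyl)bis(6-methyl-4H-pyran-4-one), via (6-methyl-4-oxo-4H-pyran-2-yl)methyllithium 3 (not isolated), via 2-(13-bromotridecyl)-6-methyl-4H-pyran-4-one 4 (not isolated)
Conditions: LDA (2.2 equiv, commercial solution), THF, –78 °C, 45 min; then 2, DMPU, –78 → 0 °C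
Reagents that add atoms: none
Why: LDA removes a methyl proton of the γ-pyranone to give the extended dienolate, which is alkylated at its exocyclic carbon by the primary dibromide at both ends (lateral lithiation/SN2 alkylation of a vinylogous ester enolate).

**Step 2**
Reactants: 5 2,2'-(tetradecane-1,14-diyl)bis(6-methyl-4H-pyran-4-one)
Product: 7 5,5'-(tetradecane-1,14-diyl)bis(benzene-1,3-diol), via hexacosane-2,4,6,21,23,25-hexaone 6 (not isolated)
Conditions: KOH (4 M aq)/EtOH, degassed, reflux, 8 h; then 2 M HCl, 0 °C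
Reagents that add atoms: water, O
Why: hydroxide opens each pyranone to the 1,3,5-triketone, whose terminal methyl carbanion (secondary ionisation of a β-diketone prefers CH3 over CH2R) adds to the chain-side ketone and dehydrates to a 5-alkylresorcinol, a net isomerisation that builds both benzene rings in one pot (Collie-type pyranone → orcinol aldol aromatisation).

**Step 3**
Reactants: 7 5,5'-(tetradecane-1,14-diyl)bis(benzene-1,3-diol)
Product: 8 3-[14-(3,5-dihydroxyphenyl)tetradecyl]-5-hydroxyphenyl trifluoromethanesulfonate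
Conditions: PhNTf2 (1.0 equiv, slow addition), K2CO3 (2.2 equiv), DMF, 0 °C → rt; unreacted 7 and over-triflated material separated and recycled
Reagents that add atoms: N-phenyl-bis(trifluoromethanesulfonimide), FC(F)(F)S(=O)(=O)N(c1ccccc1)S(=O)(=O)C(F)(F)F
Why: all four phenols are equivalent, so mono-O-sulfonylation by phenoxide attack on PhNTf2 gives a single constitutional product in roughly statistical yield, and the triflated ring's remaining phenoxide is the less nucleophilic one, which limits double triflation on one ring.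

**Step 4**
Reactants: 8 3-[14-(3,5-dihydroxyphenyl)tetradecyl]-5-hydroxyphenyl trifluoromethanesulfonate
Product: 9 2-oxa-1,3(1,3)-dibenzenacycloheptadecaphane-1^5,3^5-diol (symmetric 21-membered diaryl ether)
Conditions: Pd2(dba)3 (5 mol %), t-BuXPhos (12 mol %), K3PO4 (3 equiv), toluene/1,4-dioxane, 100 °C, syringe-pump addition to 2 mM
Reagents that add atoms: none
Why: Pd(0) inserts into the aryl triflate and either of the two equivalent phenoxides of the distal ring closes the strain-free 21-membered ring by C–O reductive elimination (Buchwald–Hartwig diaryl ether coupling under high dilution), while the triflated ring's own meta OH cannot reach its own carbon.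

**Step 5**
Reactants: 9 2-oxa-1,3(1,3)-dibenzenacycloheptadecaphane-1^5,3^5-diol
Product: 11 2-oxa-1,3(1,3)-dibenzenacycloheptadecaphane-1^2,1^5,3^5-triol (target), via macrocyclic 2-aryloxy-6-alkyl-1,4-benzoquinone 10 (not isolated)
Conditions: (KSO3)2NO (2.1 equiv), Aliquat 336 (cat.), CH2Cl2/aq KH2PO4, rt, stopped at about 60 % conversion; then aq Na2S2O4, EtOAc; recovered 9 recycled
Reagents that add atoms: potassium nitrosodisulfonate (Fremy's salt), [K+].[K+].[O]N(S(=O)(=O)[O-])S(=O)(=O)[O-]
Why: Fremy's salt oxidises a 3,5-disubstituted phenol only at the free para position, here between the aryloxy and alkyl groups, to give the 2-aryloxy-6-alkyl-p-quinone (Teuber oxidation, as for 3-alkoxy-5-alkylphenols), and dithionite reduces it to the hydroquinone; the two rings of 9 are equivalent, so mono-oxidation is statistical.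

**Compound list**
1 | 2,6-dimethyl-4H-pyran-4-one | CC1=CC(=O)C=C(C)O1 | starting material
2 | 1,12-dibromododecane | BrCCCCCCCCCCCCBr | starting material
3 | (6-methyl-4-oxo-4H-pyran-2-yl)methyllithium (lithium dienolate of 1) | [Li]CC1=CC(=O)C=C(C)O1 | intermediate
4 | 2-(13-bromotridecyl)-6-methyl-4H-pyran-4-one | CC1=CC(=O)C=C(CCCCCCCCCCCCCBr)O1 | intermediate
5 | 2,2'-(tetradecane-1,14-diyl)bis(6-methyl-4H-pyran-4-one) | CC1=CC(=O)C=C(CCCCCCCCCCCCCCC2=CC(=O)C=C(C)O2)O1 | intermediate
6 | hexacosane-2,4,6,21,23,25-hexaone | CC(=O)CC(=O)CC(=O)CCCCCCCCCCCCCCC(=O)CC(=O)CC(=O)C | intermediate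
7 | 5,5'-(tetradecane-1,14-diyl)bis(benzene-1,3-diol) | Oc1cc(O)cc(c1)CCCCCCCCCCCCCCc1cc(O)cc(O)c1 | intermediate
8 | 3-[14-(3,5-dihydroxyphenyl)tetradecyl]-5-hydroxyphenyl trifluoromethanesulfonate | Oc1cc(O)cc(c1)CCCCCCCCCCCCCCc1cc(O)cc(OS(=O)(=O)C(F)(F)F)c1 | intermediate
9 | 2-oxa-1,3(1,3)-dibenzenacycloheptadecaphane-1^5,3^5-diol (bis(3-hydroxyphenyl) ether whose 5- and 5'-positions are joined by a (CH2)14 chain) | Oc1cc2cc(c1)Oc1cc(O)cc(c1)CCCCCCCCCCCCCC2 | intermediate
10 | macrocyclic 2-aryloxy-6-alkyl-1,4-benzoquinone (quinone form of 11; one ring of 9 oxidised para to its OH) | Oc1cc2cc(c1)OC1=CC(=O)C=C(C1=O)CCCCCCCCCCCCCC2 | intermediate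
11 | 2-oxa-1,3(1,3)-dibenzenacycloheptadecaphane-1^2,1^5,3^5-triol (achiral) | Oc1cc2cc(c1)Oc1cc(O)cc(c1O)CCCCCCCCCCCCCC2 | target

**Totals**
Total step count: 5. Longest linear sequence: 5.

**Steps most likely to fail, with fallbacks**

Step 2 (twofold pyranone → resorcinol isomerisation). It could fail through the wrong aldol mode (chain CH2 attacking the acetyl group) or retro-Claisen cleavage of the triketone. The fallback gives up the de novo ring construction and sets out from 2. Heating 2 with PPh3 gives dodecane-1,12-diylbis(triphenylphosphonium) dibromide F3. A double Wittig reaction of F3 with 3,5-dimethoxybenzaldehyde (KOtBu, THF) gives 1,14-bis(3,5-dimethoxyphenyl)tetradeca-1,13-diene F4 as a Z/E mixture. Hydrogenation (H2, Pd/C) gives 1,14-bis(3,5-dimethoxyphenyl)tetradecane F5, and BBr3 (CH2Cl2, –78 °C → rt) removes the four methyl ethers, returning to the route at 7.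

Step 4 (Pd-catalysed macrocyclic etherification). It could fail through oligomerisation or slow oxidative addition into the electron-rich triflate. The fallback sets out from 8 and reverses the polarity of the aryl partner. Miyaura borylation (B2pin2, Pd(dppf)Cl2, KOAc, dioxane, 80 °C) gives 3-[14-(3,5-dihydroxyphenyl)tetradecyl]-5-(4,4,5,5-tetramethyl-1,3,2-dioxaborolan-2-yl)phenol F6. An oxidative Chan–Lam macrocyclisation (Cu(OAc)2, pyridine, 4 Å MS, air, CH2Cl2 or MeCN, 2 mM) then closes the ring and returns to the route at 9.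

Step 1 (double lateral alkylation). It could fail because the primary bromide reacts slowly or because proton transfer leads to branched over-alkylation. The fallback sets out from 1 and uses carbonyl addition instead of SN2. The lithium dienolate of 1 (LDA, THF, –78 °C) adds to commercial dodecanedial (0.5 equiv) to give 2,2'-(2,13-dihydroxytetradecane-1,14-diyl)bis(6-methyl-4H-pyran-4-one) F1 as a diastereomer mixture. Acid-catalysed dehydration (TsOH cat., toluene, Dean–Stark) gives 2,2'-[(1E,13E)-tetradeca-1,13-diene-1,14-diyl]bis(6-methyl-4H-pyran-4-one) F2. Selective hydrogenation of the two exocyclic alkenes (H2 1 atm, Pd/C or Wilkinson's catalyst, EtOAc) returns to the route at 5.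

**Further compounds**
F1 | step 1 | 2,2'-(2,13-dihydroxytetradecane-1,14-diyl)bis(6-methyl-4H-pyran-4-one) (diastereomer mixture) | CC1=CC(=O)C=C(CC(O)CCCCCCCCCCC(O)CC2=CC(=O)C=C(C)O2)O1
F2 | step 1 | 2,2'-[(1E,13E)-tetradeca-1,13-diene-1,14-diyl]bis(6-methyl-4H-pyran-4-one) | CC1=CC(=O)C=C(/C=C/CCCCCCCCCC/C=C/C2=CC(=O)C=C(C)O2)O1
F3 | step 2 | dodecane-1,12-diylbis(triphenylphosphonium) dibromide | [Br-].[Br-].c1ccc(cc1)[P+](c1ccccc1)(c1ccccc1)CCCCCCCCCCCC[P+](c1ccccc1)(c1ccccc1)c1ccccc1
F4 | step 2 | 1,14-bis(3,5-dimethoxyphenyl)tetradeca-1,13-diene (Z/E mixture) | COc1cc(OC)cc(C=CCCCCCCCCCCC=Cc2cc(OC)cc(OC)c2)c1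
F5 | step 2 | 1,14-bis(3,5-dimethoxyphenyl)tetradecane | COc1cc(OC)cc(CCCCCCCCCCCCCCc2cc(OC)cc(OC)c2)c1
F6 | step 4 | 3-[14-(3,5-dihydroxyphenyl)tetradecyl]-5-(4,4,5,5-tetramethyl-1,3,2-dioxaborolan-2-yl)phenol | Oc1cc(O)cc(c1)CCCCCCCCCCCCCCc1cc(O)cc(c1)B1OC(C)(C)C(C)(C)O1
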